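**Plan**

Locants are those of the 2,3-dihydro-1,4-benzodioxine core: O-1 and C-2 carry the 3,5-dihydroxyphenyl side, C-3 and O-4 the catechol side, C-6 of ring A the styryl arm, and C-8a (bonded to O-1) is para to C-6.
Retrosynthesis: remove six O-allyl groups; cut the aryl ether O-4–C-4a (intramolecular Ullmann etherification) to a bromo alcohol, which comes from the C-3 ketone; cut the stilbene C=C (Horner–Wadsworth–Emmons); cut C-2–C-3 and O-1–C-8a together, which leaves dithiane 3, aldehyde 5 and 3-bromo-4-fluorobenzonitrile 9.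
Forward order: the open chain is joined first in one flask from the three pieces, then the styryl arm is built on ring A, the C-3 ketone is unmasked and reduced, and the dioxane ring is closed last; deallylation gives the target.
Enabling feature: C-3 is an aroyl-level carbon that can be reversed in polarity as a 2-aryl-1,3-dithiane anion, C-2 is the carbonyl carbon of a benzaldehyde so that O-1 is born as an alkoxide, and C-8a of ring A stands para to C-6, so a nitrile at C-6 (the later styryl carbon) activates exactly the C-8a–F bond for SNAr.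
Stereochemistry: C-2 is made racemic on purpose and ends up α to the C-3 ketone; one Noyori–Ikariya transfer hydrogenation with dynamic kinetic resolution sets C-3 (catalyst) and C-2 (fast enolisation, polar Felkin–Anh) as R,R; the ring closure forms an aryl–O bond and leaves both centres as they are, which gives the trans (2R,3R) core.

Key step: step 7

Assumption: in step 11 the (S,S)-catalyst is taken to give the (R)-carbinol with syn selection of the ketone enantiomer, as in the reduction of benzoin to (R,R)-hydrobenzoin; compounds 11 to 16 are racemates at C-2.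

**Route**

Step 1
Reactants: 1 3,4-dihydroxybenzaldehyde
Product: 2 3,4-bis(allyloxy)benzaldehyde
Conditions: allyl bromide (2.5 equiv), K2CO3, DMF, 60 °C
Reagents that add atoms: allyl bromide, C=CCBr
Why: Williamson ether synthesis (SN2 of both phenoxides on allyl bromide) should mask the catechol as allyl ethers that survive organolithium, hydride, base and acid and that leave at the end under neutral conditions.

Step 2
Reactants: 2 3,4-bis(allyloxy)benzaldehyde
Product: 3 2-[3,4-bis(allyloxy)phenyl]-1,3-dithiane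
Conditions: propane-1,3-dithiol (1.1 equiv), BF3·OEt2 (0.2 equiv), CH2Cl2, 0 °C to rt
Reagents that add atoms: propane-1,3-dithiol, SCCCS
Why: Lewis-acid-catalysed thioacetalisation should give the 2-aryl-1,3-dithiane that is needed for the Corey–Seebach reversal of polarity in step 7 and that later guards the ketone during steps 8 and 9.

Step 3
Reactants: 4 3,5-dihydroxybenzaldehyde
Product: 5 3,5-bis(allyloxy)benzaldehyde
Conditions: allyl bromide (2.5 equiv), K2CO3, DMF, 60 °C
Reagents that add atoms: allyl bromide, C=CCBr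
Why: Williamson ether synthesis as in step 1.

Step 4
Reactants: 5 3,5-bis(allyloxy)benzaldehyde
Product: 6 [3,5-bis(allyloxy)phenyl]methanol
Conditions: NaBH4, MeOH, 0 °C
Reagents that add atoms: none
Why: NaBH4 reduction of the aryl aldehyde to the benzylic alcohol; no stereocentre is formed.

Step 5
Reactants: 6 [3,5-bis(allyloxy)phenyl]methanol
Product: 7 1-(bromomethyl)-3,5-bis(allyloxy)benzene
Conditions: CBr4, PPh3, CH2Cl2, 0 °C
Reagents that add atoms: carbon tetrabromide, BrC(Br)(Br)Br
Why: Appel bromination converts the benzylic alcohol into the bromide under neutral conditions that leave the allyl ethers alone.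

Step 6
Reactants: 7 1-(bromomethyl)-3,5-bis(allyloxy)benzene
Product: 8 diethyl {[3,5-bis(allyloxy)phenyl]methyl}phosphonate
Conditions: P(OEt)3 (neat), 120 °C
Reagents that add atoms: triethyl phosphite, CCOP(OCC)OCC
Why: Michaelis–Arbuzov reaction of the benzylic bromide with triethyl phosphite gives the phosphonate for the olefination in step 9.

Step 7
Reactants: 3 2-[3,4-bis(allyloxy)phenyl]-1,3-dithiane; 5 3,5-bis(allyloxy)benzaldehyde; 9 3-bromo-4-fluorobenzonitrile
Product: 12 racemic 3-bromo-4-{[3,5-bis(allyloxy)phenyl][2-(3,4-bis(allyloxy)phenyl)-1,3-dithian-2-yl]methoxy}benzonitrile, via lithiated dithiane 10 (not isolated), via lithium alkoxide 11 (not isolated)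
Conditions: n-BuLi (1.0 equiv), THF, −78 to −40 °C; 5, −78 °C; then 9 (1.2 equiv), DMPU, −78 °C to rt
Reagents that add atoms: none
Why: n-BuLi removes the C-2 proton of the 2-aryl-1,3-dithiane (Corey–Seebach reversal of polarity) and the sulfur-stabilised carbanion 10 adds to the carbonyl of 5, which forms the C-2–C-3 bond and leaves O-1 as lithium alkoxide 11; with DMPU as donor solvent this alkoxide then attacks the fluorine-bearing carbon of 9 through a Meisenheimer adduct stabilised by the para nitrile and expels fluoride (SNAr), which forms the O-1–C-8a aryl ether. The closest known reaction types are the addition of lithiated dithianes to aldehydes and the SNAr etherification of 4-fluorobenzonitriles by alkoxides, here run in one flask. No ring is closed in this step; the dioxane ring is closed later in step 12. The one new stereocentre (C-2) arises racemic, which is intended because it becomes α to the ketone and is set in step 11. The step needs chemoselectivity and site selectivity: O-arylation must beat C-arylation, which the order of addition secures because carbanion 10 is used up by 5 before 9 enters, and substitution must occur at C–F and not at C–Br, which the para nitrile (bromine is meta to it) and the better nucleofugality of fluoride in SNAr secure.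

Step 8
Reactants: 12 racemic 3-bromo-4-{[3,5-bis(allyloxy)phenyl][2-(3,4-bis(allyloxy)phenyl)-1,3-dithian-2-yl]methoxy}benzonitrile
Product: 14 racemic 3-bromo-4-{[3,5-bis(allyloxy)phenyl][2-(3,4-bis(allyloxy)phenyl)-1,3-dithian-2-yl]methoxy}benzaldehyde, via aluminium aldimine 13 (not isolated)
Conditions: i-Bu2AlH (1.3 equiv), CH2Cl2, −78 °C; then 1 M HCl, 0 °C
Reagents that add atoms: water, O
Why: i-Bu2AlH adds one hydride to the nitrile and stops at the N-aluminated aldimine 13, which is hydrolysed to the aldehyde on acidic work-up, while the dithiane (the masked ketone), the aryl bromide and the allyl ethers are inert.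

Step 9
Reactants: 14 racemic 3-bromo-4-{[3,5-bis(allyloxy)phenyl][2-(3,4-bis(allyloxy)phenyl)-1,3-dithian-2-yl]methoxy}benzaldehyde; 8 diethyl {[3,5-bis(allyloxy)phenyl]methyl}phosphonate
Product: 15 racemic 2-[3,4-bis(allyloxy)phenyl]-2-{[3,5-bis(allyloxy)phenyl](2-bromo-4-{(E)-2-[3,5-bis(allyloxy)phenyl]ethenyl}phenoxy)methyl}-1,3-dithiane
Conditions: 8 (1.2 equiv), KOtBu, THF, 0 °C to rt
Reagents that add atoms: none
Why: Horner–Wadsworth–Emmons olefination with the semistabilised benzylic phosphonate should give the (E)-stilbene, and once the formyl group is gone ring A no longer carries an acceptor para to O-1.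

Step 10
Reactants: 15 racemic 2-[3,4-bis(allyloxy)phenyl]-2-{[3,5-bis(allyloxy)phenyl](2-bromo-4-{(E)-2-[3,5-bis(allyloxy)phenyl]ethenyl}phenoxy)methyl}-1,3-dithiane
Product: 16 racemic 1-[3,4-bis(allyloxy)phenyl]-2-[3,5-bis(allyloxy)phenyl]-2-(2-bromo-4-{(E)-2-[3,5-bis(allyloxy)phenyl]ethenyl}phenoxy)ethan-1-one
Conditions: MeI (10 equiv), CaCO3, MeCN/H2O (4:1), 45 °C
Reagents that add atoms: water, O
Why: alkylative thioacetal cleavage (S-methylation, then hydrolysis of the thionium ion) frees the C-3 ketone without touching the alkenes, and the stereocentre at C-2, now α to the carbonyl, stays racemic and becomes epimerisable as planned.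

Step 11
Reactants: 16 racemic 1-[3,4-bis(allyloxy)phenyl]-2-[3,5-bis(allyloxy)phenyl]-2-(2-bromo-4-{(E)-2-[3,5-bis(allyloxy)phenyl]ethenyl}phenoxy)ethan-1-one
Product: 17 (1R,2R)-1-[3,4-bis(allyloxy)phenyl]-2-[3,5-bis(allyloxy)phenyl]-2-(2-bromo-4-{(E)-2-[3,5-bis(allyloxy)phenyl]ethenyl}phenoxy)ethan-1-ol
Conditions: RuCl[(S,S)-TsDPEN](p-cymene) (2 mol%), HCO2H/Et3N (5:2), DMF, 40 °C
Reagents that add atoms: none
Why: Noyori–Ikariya asymmetric transfer hydrogenation under dynamic kinetic resolution: the C-2 hydrogen (α to the ketone, benzylic, α-aryloxy) epimerises fast through the enol in HCO2H/Et3N, the (S,S)-catalyst delivers hydride to one carbonyl face to set C-3 as (R), and the ketone enantiomer that reacts by the polar Felkin–Anh mode is drained preferentially, which should give the syn (1R,2R)-alcohol.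

Step 12
Reactants: 17 (1R,2R)-1-[3,4-bis(allyloxy)phenyl]-2-[3,5-bis(allyloxy)phenyl]-2-(2-bromo-4-{(E)-2-[3,5-bis(allyloxy)phenyl]ethenyl}phenoxy)ethan-1-ol
Product: 18 (2R,3R)-3-[3,4-bis(allyloxy)phenyl]-2-[3,5-bis(allyloxy)phenyl]-6-{(E)-2-[3,5-bis(allyloxy)phenyl]ethenyl}-2,3-dihydro-1,4-benzodioxine
Conditions: CuI (10 mol%), 3,4,7,8-tetramethyl-1,10-phenanthroline (20 mol%), Cs2CO3 (2 equiv), toluene, 110 °C
Reagents that add atoms: none
Why: Ullmann-type copper-catalysed intramolecular etherification closes the six-membered dioxane ring by forming the O-4–C-4a bond at the aryl carbon (6-exo with respect to the aryl halide), so neither stereocentre takes part and the syn alcohol should give the trans (2R,3R) ring; with the nitrile long since converted into the styryl arm no Smiles shift of ring A between the two oxygens is possible.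

Step 13
Reactants: 18 (2R,3R)-3-[3,4-bis(allyloxy)phenyl]-2-[3,5-bis(allyloxy)phenyl]-6-{(E)-2-[3,5-bis(allyloxy)phenyl]ethenyl}-2,3-dihydro-1,4-benzodioxine
Product: 19 cassigarol E
Conditions: Pd(PPh3)4 (10 mol%), morpholine (20 equiv), THF, 40 °C, degassed
Reagents that add atoms: none
Why: Tsuji–Trost deallylation: zerovalent palladium ionises each aryl allyl ether to a π-allyl complex and a phenoxide and morpholine takes up the allyl groups, so all six phenols are freed under neutral conditions that spare the stilbene and the two benzylic C–O bonds.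

**Compound list**

1 | 3,4-dihydroxybenzaldehyde | O=Cc1ccc(O)c(O)c1 | starting material
2 | 3,4-bis(allyloxy)benzaldehyde | O=Cc1ccc(OCC=C)c(OCC=C)c1 | intermediate
3 | 2-[3,4-bis(allyloxy)phenyl]-1,3-dithiane | C=CCOc1ccc(C2SCCCS2)cc1OCC=C | intermediate
4 | 3,5-dihydroxybenzaldehyde | O=Cc1cc(O)cc(O)c1 | starting material
5 | 3,5-bis(allyloxy)benzaldehyde | O=Cc1cc(OCC=C)cc(OCC=C)c1 | intermediate
6 | [3,5-bis(allyloxy)phenyl]methanol | OCc1cc(OCC=C)cc(OCC=C)c1 | intermediate
7 | 1-(bromomethyl)-3,5-bis(allyloxy)benzene | BrCc1cc(OCC=C)cc(OCC=C)c1 | intermediate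
8 | diethyl {[3,5-bis(allyloxy)phenyl]methyl}phosphonate | CCOP(=O)(Cc1cc(OCC=C)cc(OCC=C)c1)OCC | intermediate
9 | 3-bromo-4-fluorobenzonitrile | N#Cc1ccc(F)c(Br)c1 | starting material
10 | 2-lithio-2-[3,4-bis(allyloxy)phenyl]-1,3-dithiane (lithiated dithiane, not isolated) | [Li]C1(c2ccc(OCC=C)c(OCC=C)c2)SCCCS1 | intermediate
11 | lithium [3,5-bis(allyloxy)phenyl]{2-[3,4-bis(allyloxy)phenyl]-1,3-dithian-2-yl}methanolate (lithium alkoxide, racemic, not isolated) | [Li]OC(c1cc(OCC=C)cc(OCC=C)c1)C1(c2ccc(OCC=C)c(OCC=C)c2)SCCCS1 | intermediate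
12 | racemic 3-bromo-4-{[3,5-bis(allyloxy)phenyl][2-(3,4-bis(allyloxy)phenyl)-1,3-dithian-2-yl]methoxy}benzonitrile | N#Cc1ccc(OC(c2cc(OCC=C)cc(OCC=C)c2)C2(c3ccc(OCC=C)c(OCC=C)c3)SCCCS2)c(Br)c1 | intermediate
13 | N-(diisobutylalumanyl)aldimine of 14 (aluminium aldimine, racemic, not isolated) | CC(C)C[Al](CC(C)C)N=Cc1ccc(OC(c2cc(OCC=C)cc(OCC=C)c2)C2(c3ccc(OCC=C)c(OCC=C)c3)SCCCS2)c(Br)c1 | intermediate
14 | racemic 3-bromo-4-{[3,5-bis(allyloxy)phenyl][2-(3,4-bis(allyloxy)phenyl)-1,3-dithian-2-yl]methoxy}benzaldehyde | O=Cc1ccc(OC(c2cc(OCC=C)cc(OCC=C)c2)C2(c3ccc(OCC=C)c(OCC=C)c3)SCCCS2)c(Br)c1 | intermediate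
15 | racemic 2-[3,4-bis(allyloxy)phenyl]-2-{[3,5-bis(allyloxy)phenyl](2-bromo-4-{(E)-2-[3,5-bis(allyloxy)phenyl]ethenyl}phenoxy)methyl}-1,3-dithiane | C=CCOc1cc(OCC=C)cc(/C=C/c2ccc(OC(c3cc(OCC=C)cc(OCC=C)c3)C3(c4ccc(OCC=C)c(OCC=C)c4)SCCCS3)c(Br)c2)c1 | intermediate
16 | racemic 1-[3,4-bis(allyloxy)phenyl]-2-[3,5-bis(allyloxy)phenyl]-2-(2-bromo-4-{(E)-2-[3,5-bis(allyloxy)phenyl]ethenyl}phenoxy)ethan-1-one | C=CCOc1cc(OCC=C)cc(/C=C/c2ccc(OC(c3cc(OCC=C)cc(OCC=C)c3)C(=O)c3ccc(OCC=C)c(OCC=C)c3)c(Br)c2)c1 | intermediate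
17 | (1R,2R)-1-[3,4-bis(allyloxy)phenyl]-2-[3,5-bis(allyloxy)phenyl]-2-(2-bromo-4-{(E)-2-[3,5-bis(allyloxy)phenyl]ethenyl}phenoxy)ethan-1-ol | O[C@H](c1ccc(OCC=C)c(OCC=C)c1)[C@@H](c1cc(OCC=C)cc(OCC=C)c1)Oc1ccc(/C=C/c2cc(OCC=C)cc(OCC=C)c2)cc1Br | intermediate
18 | (2R,3R)-3-[3,4-bis(allyloxy)phenyl]-2-[3,5-bis(allyloxy)phenyl]-6-{(E)-2-[3,5-bis(allyloxy)phenyl]ethenyl}-2,3-dihydro-1,4-benzodioxine (hexa-O-allyl cassigarol E) | C=CCOc1cc(OCC=C)cc(/C=C/c2ccc3c(c2)O[C@H](c2ccc(OCC=C)c(OCC=C)c2)[C@@H](c2cc(OCC=C)cc(OCC=C)c2)O3)c1 | intermediate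
19 | cassigarol E, 5-[(E)-2-[(2R,3R)-3-(3,4-dihydroxyphenyl)-2-(3,5-dihydroxyphenyl)-2,3-dihydro-1,4-benzodioxin-6-yl]ethenyl]benzene-1,3-diol | Oc1cc(O)cc(/C=C/c2ccc3c(c2)O[C@H](c2ccc(O)c(O)c2)[C@@H](c2cc(O)cc(O)c2)O3)c1 | target

**Count and risks**

Total step count: 13. Longest linear sequence: 9 steps (1, 2, 7, 8, 9, 10, 11, 12, 13).

Steps most likely to fail:

1. Step 7. The hindered lithium alkoxide may displace fluoride too slowly at the carbon flanked by bromine, so that retro-addition to the dithianyl anion or attack of the alkoxide at the nitrile takes over. The fallback makes the C-2–C-3 bond by alkylation and the O-1 ether bond by substitution at the sp3 carbon; it sets out from 3 and comes back at 16. Lithiated 3 (n-BuLi, THF, −78 °C) is alkylated with bromide 7 to give 2-[3,4-bis(allyloxy)phenyl]-2-{[3,5-bis(allyloxy)phenyl]methyl}-1,3-dithiane F1. Hydrolysis with MeI and CaCO3 in aqueous MeCN gives the deoxybenzoin 1-[3,4-bis(allyloxy)phenyl]-2-[3,5-bis(allyloxy)phenyl]ethan-1-one F2. Its lithium enolate (LiN(SiMe3)2, THF, −78 °C) is brominated with CBr4 to racemic 2-bromo-1-[3,4-bis(allyloxy)phenyl]-2-[3,5-bis(allyloxy)phenyl]ethan-1-one F3. Separately, commercial 3-bromo-4-hydroxybenzaldehyde and phosphonate 8 (KOtBu, 2.2 equiv, THF) give 2-bromo-4-{(E)-2-[3,5-bis(allyloxy)phenyl]ethenyl}phenol F4. F3 and F4 with K2CO3 in acetone (Williamson substitution) give ketone 16, and steps 11 to 13 follow unchanged.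

2. Step 11. Epimerisation at C-2 may be slower than hydride transfer, or the catalyst may discriminate poorly between the two ketone enantiomers, so that the alcohol forms as a mixture of diastereomers with the wrong C-2 epimer carried along.

3. Step 12. Carbon–oxygen bond formation at copper may be slow for the hindered secondary benzylic alkoxide and the electron-rich aryl bromide, so that protodebromination or oxidation of the alcohol competes. The fallback closes the ring at the sp3 carbon instead of the arene; it sets out from 17 and comes back at 18. Bromine–lithium exchange (n-BuLi, 2.2 equiv, THF, −78 °C), quench with B(OMe)3 and oxidation (H2O2, NaOH, 0 °C) give the phenol (1R,2R)-1-[3,4-bis(allyloxy)phenyl]-2-[3,5-bis(allyloxy)phenyl]-2-(2-hydroxy-4-{(E)-2-[3,5-bis(allyloxy)phenyl]ethenyl}phenoxy)ethan-1-ol F5. Catalytic p-TsOH in CH2Cl2 ionises the 4-alkoxybenzylic C-3 alcohol and the phenol closes the dioxane ring at C-3 under thermodynamic control to the trans isomer 18; C-2 is not touched and the allyl ethers are stable to acid.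

Further compounds
F1 | step 7 | 2-[3,4-bis(allyloxy)phenyl]-2-{[3,5-bis(allyloxy)phenyl]methyl}-1,3-dithiane | C=CCOc1cc(OCC=C)cc(CC2(c3ccc(OCC=C)c(OCC=C)c3)SCCCS2)c1
F2 | step 7 | 1-[3,4-bis(allyloxy)phenyl]-2-[3,5-bis(allyloxy)phenyl]ethan-1-one | C=CCOc1cc(OCC=C)cc(CC(=O)c2ccc(OCC=C)c(OCC=C)c2)c1
F3 | step 7 | racemic 2-bromo-1-[3,4-bis(allyloxy)phenyl]-2-[3,5-bis(allyloxy)phenyl]ethan-1-one | C=CCOc1cc(OCC=C)cc(C(Br)C(=O)c2ccc(OCC=C)c(OCC=C)c2)c1
F4 | step 7 | 2-bromo-4-{(E)-2-[3,5-bis(allyloxy)phenyl]ethenyl}phenol | Oc1ccc(/C=C/c2cc(OCC=C)cc(OCC=C)c2)cc1Br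
F5 | step 12 | (1R,2R)-1-[3,4-bis(allyloxy)phenyl]-2-[3,5-bis(allyloxy)phenyl]-2-(2-hydroxy-4-{(E)-2-[3,5-bis(allyloxy)phenyl]ethenyl}phenoxy)ethan-1-ol | O[C@H](c1ccc(OCC=C)c(OCC=C)c1)[C@@H](c1cc(OCC=C)cc(OCC=C)c1)Oc1ccc(/C=C/c2cc(OCC=C)cc(OCC=C)c2)cc1O
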